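## Retrosynthetic overview
1. Both C14 halves are resveratrol 1. One copy is used as it is (unit A, gives C7, C8 and their two aryl groups). The other is used as its 4'-O-acetate 2 (unit B, gives the six-membered ring and the styryl arm).
2. Key disconnection: C8–C10' and C7–C12' are cut together. This is an oxidative, dearomatising formal [5+2] union of the A alkene with C10'–C11'–C12' of the B resorcinol ring, forming the cyclopentanone. It is run as a cross-coupling under a chiral Brønsted acid.
3. Order in the flask: A is oxidised at its 4-OH (iodane 3), then the C8–C10' bond gives the non-aromatic p-quinone methide/dienone 4. Attack of C12' on C7 then closes the five-membered ring, and with it the bicycle 5, before ring B can rearomatise. The six-membered ring is the former arene.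
4. All four stereocentres arise in that one operation. The last step only removes the acetate (5 → 6, the target).

Assumption (biogenesis): the target is taken to arise from the 8–10' coupling product of two resveratrol units, whose enol carbon C12' adds to the quinone methide carbon C7 before rearomatisation; this is the branch point to (+)-ε-viniferin, which has the same spatial arrangement at C7 and C8.
Assumption (catalyst): the sense of induction of this new reaction cannot be predicted; the route is written for the enantiomer of the catalyst that delivers 5, and both enantiomers are equally available.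
Locants: unit A has C1–C6 as the 4-hydroxyphenyl ring, C7=C8 as the alkene (C8 next to the resorcinol ring) and C9–C14 as the resorcinol ring; unit B uses the same locants with primes.

## Route

Step 1
Reactants: 1 resveratrol [(E)-3,5,4'-trihydroxystilbene]
Product: 2 4'-O-acetylresveratrol [4-[(E)-2-(3,5-dihydroxyphenyl)ethenyl]phenyl acetate]
Conditions: vinyl acetate (5 equiv), immobilised Candida antarctica lipase B (CALB), 2-methylbutan-2-ol, 45 °C, 72 h
Reagents that add atoms: vinyl acetate, C=COC(C)=O
Why: Lipase-catalysed irreversible transesterification, in which the narrow CALB pocket accepts only the unhindered 4'-OH at the end of the rod-shaped stilbene and the enol leaving group tautomerises so the reaction cannot reverse; no stereocentre is formed.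

Step 2
Reactants: 1 resveratrol (unit A, 1.0 equiv, added by syringe pump over 6 h); 2 4'-O-acetylresveratrol (unit B, 3.0 equiv, excess recovered)
Product: 5 (1R,5S,6R,7R)-6-(3,5-dihydroxyphenyl)-7-(4-hydroxyphenyl)-4-[(E)-2-(4-acetoxyphenyl)ethenyl]bicyclo[3.2.1]oct-3-ene-2,8-dione, via aryloxyiodane 3 (not isolated), via quinone-methide dienone 4 (not isolated)
Conditions: PhIO (1.05 equiv, suspended), 3,3'-bis(2,4,6-triisopropylphenyl)-BINOL N-triflylphosphoramide (10 mol %, whichever enantiomer leads to 5 as drawn), 4 Å MS, EtCN/CH2Cl2 1:1, −40 °C; cold pH 6 buffer quench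
Reagents that add atoms: none
Why: Proposed new method: polymeric PhIO is dissolved only by the chiral acid, so no achiral acid or basic ligand is present, and it binds the one 4-hydroxystilbene OH in the flask to give 3 (iodanes on resorcinol OH groups form reversibly but have no conjugated path to collapse, and 4'-O-capped resveratrols do not react with phenol oxidants); C10' of 2, whose 11'-OH is hydrogen-bonded to the phosphoramidate while the acidic N–H activates the O4–I–OH end (about 6 Å apart, a span such acids bridge in p-quinone methide additions), attacks C8 in a vinylogous displacement of PhI and water from a parallel, slip-stacked pair of stilbenes on the face left open by the 3,3'-aryl groups, which sets C8 (R) and C10' (S) and places the 3,5-dihydroxyphenyl group endo over the B vinyl group; the hydrogen-bonded O–H proton is lost faster than C10'–H to give 4, whose β-hydroxyenone carbon C12' closes on the acid-activated quinone methide carbon C7 (intramolecular 1,6-conjugate addition), the E geometry being carried over so that the C7 aryl group ends trans and exo and both bridgeheads follow from the ring; overall this is a stepwise cationic [5+2] phenol–styrene cycloaddition of Büchi type, the closest known reactions being the quinone-ketal and anodic [5+2] additions of 3-alkoxyphenol-derived cations to E-propenylarenes (bicyclo[3.2.1]oct-3-ene-2,8-diones as kinetic low-temperature products with bridgehead H retained), their Ti–TADDOLate enantioselective variant, the Tl(III)- and Fe(III)-induced 8–10' dimerisation of free resveratrol, and chiral-phosphoric-acid 1,6-additions of phenols to p-quinone methides.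

Step 3
Reactants: 5 4'-O-acetyl derivative of the target
Product: 6 (1R,5S,6R,7R)-6-(3,5-dihydroxyphenyl)-7-(4-hydroxyphenyl)-4-[(E)-2-(4-hydroxyphenyl)ethenyl]bicyclo[3.2.1]oct-3-ene-2,8-dione
Conditions: immobilised CALB, n-BuOH (10 equiv), t-BuOMe/THF 4:1, 40 °C
Reagents that add atoms: none
Why: Lipase-catalysed alcoholysis (transesterification) at neutral pH, in which the acetate sits at the far end of the styryl arm like the 4'-acetate that CALB cleaves first in resveratrol esters, the absence of acid and base shuts off retro-1,6-addition (C7–C12') and retro-Claisen opening of the β-diketone, and the four stereocentres (two of them bridgeheads that cannot enolise, Bredt) are untouched.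

## Compound list
1 | resveratrol | Oc1ccc(/C=C/c2cc(O)cc(O)c2)cc1 | starting material
2 | 4'-O-acetylresveratrol | CC(=O)Oc1ccc(/C=C/c2cc(O)cc(O)c2)cc1 | intermediate
3 | hydroxy(phenyl){4-[(E)-2-(3,5-dihydroxyphenyl)ethenyl]phenoxy}-λ3-iodane | OI(c1ccccc1)Oc1ccc(/C=C/c2cc(O)cc(O)c2)cc1 | intermediate
4 | (6S)-6-[(1R)-1-(3,5-dihydroxyphenyl)-2-(4-oxocyclohexa-2,5-dien-1-ylidene)ethyl]-3-hydroxy-5-[(E)-2-(4-acetoxyphenyl)ethenyl]cyclohexa-2,4-dien-1-one | O=C1C=C(O)C=C(/C=C/c2ccc(OC(C)=O)cc2)[C@@H]1[C@H](c1cc(O)cc(O)c1)C=C1C=CC(=O)C=C1 | intermediate
5 | 4'-O-acetyl derivative of the target (1R,5S,6R,7R) | O=C1C=C(/C=C/c2ccc(OC(C)=O)cc2)[C@H]2C(=O)[C@@H]1[C@H](c1ccc(O)cc1)[C@H]2c1cc(O)cc(O)c1 | intermediate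
6 | (1R,5S,6R,7R)-6-(3,5-dihydroxyphenyl)-7-(4-hydroxyphenyl)-4-[(E)-2-(4-hydroxyphenyl)ethenyl]bicyclo[3.2.1]oct-3-ene-2,8-dione | O=C1C=C(/C=C/c2ccc(O)cc2)[C@H]2C(=O)[C@@H]1[C@H](c1ccc(O)cc1)[C@H]2c1cc(O)cc(O)c1 | target

## Count and risks
Total steps: 3. Longest linear sequence: 3 (1 → 2 → 5 → 6).

**Step 2 (highest risk).**
- The acid may act as a proton shuttle and rearomatise 4, after which only O11' can close, giving the ε-viniferin-type dihydrobenzofuran.
- C12' may attack C8 first.
- 2 may be arylated at iodine.
- The remote ion pair may give low ee.

The fallback sets out from 2 and comes back at 5. Absolute control moves from the catalyst to a covalently bound chiral-pool group. This frees the choice of medium for the strongly ionising, non-basic solvent that best favours the cationic closure. Compound 2 is coupled with commercial polydatin (resveratrol 3-O-β-D-glucopyranoside) in place of 1, using PhI(OAc)2 in HFIP/CH2Cl2 1:4 at −40 °C. Two products form that differ in the configuration of the whole aglycone: the target's 4'-O-acetyl 11-O-β-D-glucopyranoside F1 and its aglycone-antipodal diastereomer F2. They are diastereomers and are separated by reversed-phase chromatography. Almond β-glucosidase (pH 5 acetate buffer, 10 % DMSO, 37 °C) then removes the sugar from F1 to give 5.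

**Step 3.** The lipase may not accept the bulky ester, or 5 and 6 may open by retro-1,6-addition during long contact times. The fallback sets out from 1 and comes back at 6. The cap is left out, so no deprotection is needed. PhIO (0.3 equiv, in portions) is added to 1 alone under the catalyst and conditions of step 2. Iodane 3 then always meets a large excess of unoxidised 1 as the nucleophile. The free-phenol quinone-methide dienone F3 closes as before and gives 6 directly, and unreacted 1 is recovered. The price is lower chemoselectivity, because the alkene and 4-OH of the nucleophilic partner are no longer masked.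

**Step 1.** Conversion may be slow or incomplete, and some 3-O-acetate may form. The fallback sets out from 1 and comes back at 2. Regiocontrol comes from acidity instead of an enzyme pocket. NaOH (1.0 equiv) in DMSO at room temperature forms sodium resveratrol 4'-phenoxide F4, because the 4'-OH is the most acidic (its anion is conjugated through the stilbene). Ac2O (1.0 equiv) then acylates that oxygen to give 2.

## Further compounds
F1 | step 2 | 4'-O-acetyl 11-O-β-D-glucopyranoside of the target (aglycone 1R,5S,6R,7R) | O=C1C=C(/C=C/c2ccc(OC(C)=O)cc2)[C@H]2C(=O)[C@@H]1[C@H](c1ccc(O)cc1)[C@H]2c1cc(O)cc(O[C@H]2[C@@H]([C@H]([C@@H]([C@H](O2)CO)O)O)O)c1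
F2 | step 2 | ent-aglycone diastereomer of F1 (aglycone 1S,5R,6S,7S) | O=C1C=C(/C=C/c2ccc(OC(C)=O)cc2)[C@@H]2C(=O)[C@H]1[C@@H](c1ccc(O)cc1)[C@@H]2c1cc(O)cc(O[C@H]2[C@@H]([C@H]([C@@H]([C@H](O2)CO)O)O)O)c1
F3 | step 3 | (6S)-6-[(1R)-1-(3,5-dihydroxyphenyl)-2-(4-oxocyclohexa-2,5-dien-1-ylidene)ethyl]-3-hydroxy-5-[(E)-2-(4-hydroxyphenyl)ethenyl]cyclohexa-2,4-dien-1-one | O=C1C=C(O)C=C(/C=C/c2ccc(O)cc2)[C@@H]1[C@H](c1cc(O)cc(O)c1)C=C1C=CC(=O)C=C1
F4 | step 1 | sodium 4-[(E)-2-(3,5-dihydroxyphenyl)ethenyl]phenolate | [Na+].[O-]c1ccc(/C=C/c2cc(O)cc(O)c2)cc1
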